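The route rests on the bond between C1 of the 14-membered ring (the only stereocentre, a methine flanked by ring CH2 groups C2 and C14) and C15, the exocyclic 1,1-disubstituted alkene carbon. A C1–B bond stands in for it: Zweifel olefination lets a Shapiro-derived 2-lithio-1,5-diene capture an open-chain (R)-secondary pinacol boronic ester and moves C1 from boron to C15 with retention, so the whole side chain and the stereocentre are delivered in one transition-metal-free operation. The boronic ester, assembled by sparteine-controlled lithiation–borylation of a Z-allyl boronate (C2–C7) and an E-chloroalkyl benzoate (C9–C14, C1), holds every ring carbon except C8; phosphonoacetate supplies C8 and closes the ring by Horner–Wadsworth–Emmons olefination.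

Key step: step 8

Remark: ring atoms are numbered C1 (stereocentre), C2, C3=C4(CH3), C5, C6, C7=C8(CH2OH), C9, C10, C11=C12(CH3), C13, C14; C15 is the exocyclic alkene carbon bonded to C1.

Step 1
Reactants: 1 6-methylhept-5-en-2-one; 2 2,4,6-triisopropylbenzenesulfonohydrazide
Product: 3 (E)-N'-(6-methylhept-5-en-2-ylidene)-2,4,6-triisopropylbenzenesulfonohydrazide
Conditions: MeOH, cat. conc. HCl, 20 °C
Reagents that add atoms: none
Why: Acid-catalysed condensation of the methyl ketone with the arylsulfonylhydrazide (hydrazone formation) should give the crystalline E-hydrazone that a Shapiro reaction needs.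

Step 2
Reactants: 4 2-(2-bromoethyl)-1,3-dioxolane; 5 propyne
Product: 9 2-[(3Z)-4-iodo-3-methylbut-3-en-1-yl]-1,3-dioxolane, via Grignard reagent 6 (not isolated), via alkylcopper 7 (not isolated), via alkenylcopper 8 (not isolated)
Conditions: Mg, THF, 25 °C; CuBr·SMe2, Et2O/Me2S, −45 °C; propyne, −25 °C; I2, −78 → 0 °C
Reagents that add atoms: iodine, II
Why: Normant carbocupration: the alkylcopper adds syn across propyne with the alkyl group on the internal carbon, so copper and the new chain are cis, and iodinolysis with retention should fix the Z geometry of the future C3=C4 bond.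

Step 3
Reactants: 9 2-[(3Z)-4-iodo-3-methylbut-3-en-1-yl]-1,3-dioxolane; 10 2-(chloromethyl)-4,4,5,5-tetramethyl-1,3,2-dioxaborolane
Product: 13 2-[(2Z)-5-(1,3-dioxolan-2-yl)-3-methylpent-2-en-1-yl]-4,4,5,5-tetramethyl-1,3,2-dioxaborolane, via alkenyllithium 11 (not isolated), via boronate complex 12 (not isolated)
Conditions: t-BuLi (2 equiv), Et2O, −78 °C; then 10, −78 → 20 °C
Reagents that add atoms: none
Why: Iodine–lithium exchange with retention of alkene geometry followed by a Matteson-type homologation (the alkenyllithium adds to boron, then 1,2-migration displaces chloride) should give the Z-allylboronate without allylic transposition.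

Step 4
Reactants: 14 pent-4-yn-1-ol
Product: 15 pent-4-yn-1-yl 2,4,6-triisopropylbenzoate
Conditions: 2,4,6-triisopropylbenzoyl chloride, Et3N, DMAP (cat.), CH2Cl2, 40 °C
Reagents that add atoms: 2,4,6-triisopropylbenzoyl chloride, CC(C)c1cc(C(C)C)c(C(=O)Cl)c(C(C)C)c1
Why: Acylation of the primary alcohol (esterification) installs the hindered triisopropylbenzoate that later directs α-lithiation and is inert to the organoaluminium and organolithium reagents of step 5.

Step 5
Reactants: 15 pent-4-yn-1-yl 2,4,6-triisopropylbenzoate; 16 oxirane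
Product: 19 (4E)-7-hydroxy-4-methylhept-4-en-1-yl 2,4,6-triisopropylbenzoate, via alkenylalane 17 (not isolated), via lithium alanate 18 (not isolated)
Conditions: Me3Al, Cp2ZrCl2 (cat.), CH2Cl2, 0 → 20 °C; evaporate; n-BuLi, THF/hexane, −30 °C; oxirane, −30 → 20 °C; aq. Rochelle salt
Reagents that add atoms: trimethylaluminium, C[Al](C)C
Why: Negishi zirconium-catalysed carboalumination adds methyl and aluminium syn to the alkyne with methyl on the internal carbon, and the derived alanate opens oxirane with retention, which should give the E geometry of the future C11=C12 bond.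

Step 6
Reactants: 19 (4E)-7-hydroxy-4-methylhept-4-en-1-yl 2,4,6-triisopropylbenzoate
Product: 20 (4E)-7-chloro-4-methylhept-4-en-1-yl 2,4,6-triisopropylbenzoate
Conditions: PPh3, NCS, CH2Cl2, 0 → 20 °C
Reagents that add atoms: N-chlorosuccinimide, O=C1CCC(=O)N1Cl
Why: Appel-type chlorination (SN2 at the primary carbon) converts the alcohol into a chloride that should tolerate the cold organolithium steps and later serve as the alkylating end.

Step 7
Reactants: 20 (4E)-7-chloro-4-methylhept-4-en-1-yl 2,4,6-triisopropylbenzoate; 13 2-[(2Z)-5-(1,3-dioxolan-2-yl)-3-methylpent-2-en-1-yl]-4,4,5,5-tetramethyl-1,3,2-dioxaborolane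
Product: 23 2-[(3Z,6R,9E)-12-chloro-1-(1,3-dioxolan-2-yl)-3,9-dimethyldodeca-3,9-dien-6-yl]-4,4,5,5-tetramethyl-1,3,2-dioxaborolane, via lithiated benzoate 21 (not isolated), via boronate complex 22 (not isolated)
Conditions: s-BuLi, (−)-sparteine, Et2O, −78 °C, 5 h; then 13, −78 °C; then 35 °C, 12 h
Reagents that add atoms: none
Why: Hoppe–Aggarwal lithiation–borylation: s-BuLi/(−)-sparteine removes the pro-S α-proton, 13 adds to the configurationally stable organolithium with retention, and 1,2-migration of the allyl group with loss of the benzoate inverts the carbon, which should set the R configuration at C1 while joining C1 to C2 without allylic transposition.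

Step 8
Reactants: 3 (E)-N'-(6-methylhept-5-en-2-ylidene)-2,4,6-triisopropylbenzenesulfonohydrazide; 23 2-[(3Z,6R,9E)-12-chloro-1-(1,3-dioxolan-2-yl)-3,9-dimethyldodeca-3,9-dien-6-yl]-4,4,5,5-tetramethyl-1,3,2-dioxaborolane
Product: 27 2-[(3Z,6R,9E)-12-chloro-3,9-dimethyl-6-(6-methylhepta-1,5-dien-2-yl)dodeca-3,9-dien-1-yl]-1,3-dioxolane, via alkenyllithium 24 (not isolated), via boronate complex 25 (not isolated), via iodoboronic ester 26 (not isolated)
Conditions: 3 (excess), s-BuLi (2 equiv per 3), THF, −78 → 0 °C; then 23, −78 °C; I2, MeOH, −78 °C; NaOMe, MeOH, −78 → 20 °C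
Reagents that add atoms: none
Why: Regioselective Shapiro reaction of 3 (kinetic, syn-directed deprotonation at the methyl group, then loss of N2 and sulfinate) gives alkenyllithium 24, which adds to the boron of 23 to give boronate 25; iodine then forms an iodonium ion on the electron-rich boron-bound alkene and triggers 1,2-migration of C1 from boron to C15, making the C1–C15 bond in 26, and methoxide-induced anti-elimination of boron and iodide unveils the 1,1-disubstituted alkene. The closest known reaction type is the Zweifel olefination of secondary pinacol boronic esters with α-substituted vinyllithium reagents. No ring is closed. No new stereocentre arises: the migrating C1 keeps its configuration (stereoretentive 1,2-metalate shift), so the R centre set in step 7 becomes the R centre of the target. The step needs chemoselective attack of iodine on the boronate alkene rather than on the two trisubstituted alkenes of 23 and the one in the side chain, which the much higher nucleophilicity of the ate complex at −78 °C should secure, and complete ate-complex formation, which excess 24 should secure; the alkyl chloride and the acetal are inert to all reagents.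

Step 9
Reactants: 27 2-[(3Z,6R,9E)-12-chloro-3,9-dimethyl-6-(6-methylhepta-1,5-dien-2-yl)dodeca-3,9-dien-1-yl]-1,3-dioxolane; 28 triethyl phosphonoacetate
Product: 30 ethyl (5E,9R,11Z)-2-(diethoxyphosphoryl)-14-(1,3-dioxolan-2-yl)-6,12-dimethyl-9-(6-methylhepta-1,5-dien-2-yl)tetradeca-5,11-dienoate (both C2 epimers), via sodium phosphonoacetate 29 (not isolated)
Conditions: 28 (excess), NaH, DMF, 0 °C; then 27, NaI (cat.), 70 °C
Reagents that add atoms: none
Why: C-Alkylation of the soft phosphonoacetate anion by the primary chloride under in situ Finkelstein activation (malonate-type alkylation) should install C8 together with its ester and phosphonate; the new C8 centre forms as both epimers and is destroyed in step 11.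

Step 10
Reactants: 30 ethyl (5E,9R,11Z)-2-(diethoxyphosphoryl)-14-(1,3-dioxolan-2-yl)-6,12-dimethyl-9-(6-methylhepta-1,5-dien-2-yl)tetradeca-5,11-dienoate
Product: 31 ethyl (5E,9R,11Z)-2-(diethoxyphosphoryl)-6,12-dimethyl-9-(6-methylhepta-1,5-dien-2-yl)-15-oxopentadeca-5,11-dienoate
Conditions: 1 M aq. HCl, THF, 20 °C
Reagents that add atoms: water, O
Why: Acid-catalysed acetal hydrolysis frees the C7 aldehyde under conditions mild enough for the isolated alkenes, the phosphonate and the ester.

Step 11
Reactants: 31 ethyl (5E,9R,11Z)-2-(diethoxyphosphoryl)-6,12-dimethyl-9-(6-methylhepta-1,5-dien-2-yl)-15-oxopentadeca-5,11-dienoate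
Product: 32 ethyl (1E,5Z,8R,11E)-5,11-dimethyl-8-(6-methylhepta-1,5-dien-2-yl)cyclotetradeca-1,5,11-triene-1-carboxylate
Conditions: LiCl, DBU, MeCN, 20 °C, 1 mM, slow addition of 31
Reagents that add atoms: none
Why: Intramolecular Horner–Wadsworth–Emmons olefination under Masamune–Roush conditions at high dilution should close the 14-membered ring and give the thermodynamically preferred E-enoate (ester trans to C6, so that C6 and C9 are cis as in the target).

Step 12
Reactants: 32 ethyl (1E,5Z,8R,11E)-5,11-dimethyl-8-(6-methylhepta-1,5-dien-2-yl)cyclotetradeca-1,5,11-triene-1-carboxylate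
Product: 33 [(1E,5Z,8R,11E)-5,11-dimethyl-8-(6-methylhepta-1,5-dien-2-yl)cyclotetradeca-1,5,11-trien-1-yl]methanol
Conditions: DIBAL-H, CH2Cl2, −78 °C; aq. Rochelle salt
Reagents that add atoms: none
Why: DIBAL-H reduces the conjugated ester in a 1,2 sense to the allylic alcohol without touching the alkenes or the stereocentre (ester reduction).

Compound list
1 | 6-methylhept-5-en-2-one | CC(=O)CCC=C(C)C | starting material
2 | 2,4,6-triisopropylbenzenesulfonohydrazide | CC(C)c1cc(C(C)C)c(S(=O)(=O)NN)c(C(C)C)c1 | starting material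
3 | (E)-N'-(6-methylhept-5-en-2-ylidene)-2,4,6-triisopropylbenzenesulfonohydrazide | CC(C)=CCC/C(C)=N/NS(=O)(=O)c1c(C(C)C)cc(C(C)C)cc1C(C)C | intermediate
4 | 2-(2-bromoethyl)-1,3-dioxolane | BrCCC1OCCO1 | starting material
5 | propyne | CC#C | starting material
6 | [2-(1,3-dioxolan-2-yl)ethyl]magnesium bromide (not isolated) | Br[Mg]CCC1OCCO1 | intermediate
7 | [2-(1,3-dioxolan-2-yl)ethyl]copper (not isolated) | [Cu]CCC1OCCO1 | intermediate
8 | [(1Z)-4-(1,3-dioxolan-2-yl)-2-methylbut-1-en-1-yl]copper (not isolated) | [Cu]/C=C(/C)CCC1OCCO1 | intermediate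
9 | 2-[(3Z)-4-iodo-3-methylbut-3-en-1-yl]-1,3-dioxolane | I/C=C(/C)CCC1OCCO1 | intermediate
10 | 2-(chloromethyl)-4,4,5,5-tetramethyl-1,3,2-dioxaborolane | ClCB1OC(C)(C)C(C)(C)O1 | starting material
11 | [(1Z)-4-(1,3-dioxolan-2-yl)-2-methylbut-1-en-1-yl]lithium (not isolated) | [Li]/C=C(/C)CCC1OCCO1 | intermediate
12 | lithium (chloromethyl)[(1Z)-4-(1,3-dioxolan-2-yl)-2-methylbut-1-en-1-yl](pinacolato)borate (not isolated) | [Li+].ClC[B-]1(/C=C(/C)CCC2OCCO2)OC(C)(C)C(C)(C)O1 | intermediate
13 | 2-[(2Z)-5-(1,3-dioxolan-2-yl)-3-methylpent-2-en-1-yl]-4,4,5,5-tetramethyl-1,3,2-dioxaborolane | CC1(C)OB(C/C=C(/C)CCC2OCCO2)OC1(C)C | intermediate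
14 | pent-4-yn-1-ol | C#CCCCO | starting material
15 | pent-4-yn-1-yl 2,4,6-triisopropylbenzoate | C#CCCCOC(=O)c1c(C(C)C)cc(C(C)C)cc1C(C)C | intermediate
16 | oxirane | C1CO1 | starting material
17 | dimethyl[(1E)-2-methyl-5-(2,4,6-triisopropylbenzoyloxy)pent-1-en-1-yl]alane (not isolated) | C[Al](C)/C=C(\C)CCCOC(=O)c1c(C(C)C)cc(C(C)C)cc1C(C)C | intermediate
18 | lithium butyl(dimethyl)[(1E)-2-methyl-5-(2,4,6-triisopropylbenzoyloxy)pent-1-en-1-yl]aluminate (not isolated) | [Li+].CCCC[Al-](C)(C)/C=C(\C)CCCOC(=O)c1c(C(C)C)cc(C(C)C)cc1C(C)C | intermediate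
19 | (4E)-7-hydroxy-4-methylhept-4-en-1-yl 2,4,6-triisopropylbenzoate | OCC/C=C(\C)CCCOC(=O)c1c(C(C)C)cc(C(C)C)cc1C(C)C | intermediate
20 | (4E)-7-chloro-4-methylhept-4-en-1-yl 2,4,6-triisopropylbenzoate | ClCC/C=C(\C)CCCOC(=O)c1c(C(C)C)cc(C(C)C)cc1C(C)C | intermediate
21 | [(1S,4E)-7-chloro-4-methyl-1-(2,4,6-triisopropylbenzoyloxy)hept-4-en-1-yl]lithium, sparteine complex (not isolated) | [Li][C@H](OC(=O)c1c(C(C)C)cc(C(C)C)cc1C(C)C)CC/C(C)=C/CCCl | intermediate
22 | lithium [(1S,4E)-7-chloro-4-methyl-1-(2,4,6-triisopropylbenzoyloxy)hept-4-en-1-yl][(2Z)-5-(1,3-dioxolan-2-yl)-3-methylpent-2-en-1-yl](pinacolato)borate (not isolated) | [Li+].CC1(C)O[B-](C/C=C(/C)CCC2OCCO2)([C@H](OC(=O)c3c(C(C)C)cc(C(C)C)cc3C(C)C)CC/C(C)=C/CCCl)OC1(C)C | intermediate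
23 | 2-[(3Z,6R,9E)-12-chloro-1-(1,3-dioxolan-2-yl)-3,9-dimethyldodeca-3,9-dien-6-yl]-4,4,5,5-tetramethyl-1,3,2-dioxaborolane | CC1(C)OB([C@@H](C/C=C(/C)CCC2OCCO2)CC/C(C)=C/CCCl)OC1(C)C | intermediate
24 | (6-methylhepta-1,5-dien-2-yl)lithium (not isolated) | [Li]C(=C)CCC=C(C)C | intermediate
25 | lithium [(3Z,6R,9E)-12-chloro-1-(1,3-dioxolan-2-yl)-3,9-dimethyldodeca-3,9-dien-6-yl](6-methylhepta-1,5-dien-2-yl)(pinacolato)borate (not isolated) | [Li+].CC1(C)O[B-](C(=C)CCC=C(C)C)([C@@H](C/C=C(/C)CCC2OCCO2)CC/C(C)=C/CCCl)OC1(C)C | intermediate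
26 | β-iodoboronic ester: pinacol ester of the boronic acid whose boron sits on a quaternary carbon bearing CH2I, the 4-methylpent-3-enyl chain and C1 (R at C1, both epimers at the quaternary carbon; not isolated) | CC1(C)OB(C(CI)(CCC=C(C)C)[C@@H](C/C=C(/C)CCC2OCCO2)CC/C(C)=C/CCCl)OC1(C)C | intermediate
27 | 2-[(3Z,6R,9E)-12-chloro-3,9-dimethyl-6-(6-methylhepta-1,5-dien-2-yl)dodeca-3,9-dien-1-yl]-1,3-dioxolane | C=C(CCC=C(C)C)[C@@H](C/C=C(/C)CCC1OCCO1)CC/C(C)=C/CCCl | intermediate
28 | triethyl phosphonoacetate | CCOC(=O)CP(=O)(OCC)OCC | starting material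
29 | sodium salt of triethyl phosphonoacetate (not isolated) | [Na+].CCOC(=O)[CH-]P(=O)(OCC)OCC | intermediate
30 | ethyl (5E,9R,11Z)-2-(diethoxyphosphoryl)-14-(1,3-dioxolan-2-yl)-6,12-dimethyl-9-(6-methylhepta-1,5-dien-2-yl)tetradeca-5,11-dienoate (both C2 epimers) | CCOC(=O)C(CC/C=C(\C)CC[C@H](C/C=C(/C)CCC1OCCO1)C(=C)CCC=C(C)C)P(=O)(OCC)OCC | intermediate
31 | ethyl (5E,9R,11Z)-2-(diethoxyphosphoryl)-6,12-dimethyl-9-(6-methylhepta-1,5-dien-2-yl)-15-oxopentadeca-5,11-dienoate (both C2 epimers) | CCOC(=O)C(CC/C=C(\C)CC[C@H](C/C=C(/C)CCC=O)C(=C)CCC=C(C)C)P(=O)(OCC)OCC | intermediate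
32 | ethyl (1E,5Z,8R,11E)-5,11-dimethyl-8-(6-methylhepta-1,5-dien-2-yl)cyclotetradeca-1,5,11-triene-1-carboxylate | C=C(CCC=C(C)C)[C@H]1C/C=C(/C)CC/C=C(/C(=O)OCC)CC/C=C(\C)CC1 | intermediate
33 | [(1E,5Z,8R,11E)-5,11-dimethyl-8-(6-methylhepta-1,5-dien-2-yl)cyclotetradeca-1,5,11-trien-1-yl]methanol | C=C(CCC=C(C)C)[C@H]1C/C=C(/C)CC/C=C(/CO)CC/C=C(\C)CC1 | target

Total step count: 12. Longest linear sequence: 9 steps (steps 4 to 12, from pent-4-yn-1-ol 14).

Steps most likely to fail

Step 8 (key step). The α-branched alkenyllithium may add incompletely to the secondary boronic ester, the Shapiro deprotonation may give some internal alkenyllithium, and iodine may attack the trisubstituted alkenes. The fallback sets out from 23 and comes back at 27; it transfers only a two-carbon alkenyl unit and grows the chain afterwards. Zweifel olefination of 23 with the small 1-ethoxyvinyllithium (ethyl vinyl ether, t-BuLi, THF; then I2/MeOH, NaOMe) should give the enol ether F1. Brief treatment with dilute aqueous HCl in THF at 0 °C, where the enol ether is hydrolysed far faster than the dioxolane, should give the methyl ketone F2. Kinetic deprotonation at the methyl group (LDA, THF, −78 °C) and alkylation with 1-bromo-3-methylbut-2-ene should give the prenylated ketone F3. Wittig methylenation (Ph3P=CH2, THF, −78 → 0 °C) then returns to 27.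

Step 7. The 1,2-migration of the allyl group in the boronate complex may be slow, the organolithium base may eliminate HCl from the homoallylic chloride, and the lithiation may proceed with reduced enantioselectivity. The fallback sets out from 20 and 3 and comes back at 27; it inverts the order in which the two carbon substituents are attached to C1. Shapiro reaction of 3 and quenching with 2-isopropoxy-4,4,5,5-tetramethyl-1,3,2-dioxaborolane should give the alkenylboronic ester F4. Lithiation of 20 with s-BuLi/(+)-sparteine (the opposite enantiomer is required because the order of attachment changes), borylation with F4 and 1,2-migration of the alkenyl group should give the allylic boronic ester F5. One-carbon Matteson homologation (BrCH2Cl, n-BuLi, THF, −78 → 20 °C) should give the primary boronic ester F6. B-alkyl Suzuki–Miyaura coupling with the Z-alkenyl iodide 9 (Pd(OAc)2, RuPhos, aq. K3PO4, toluene, 80 °C), which keeps the alkene geometry, returns to 27.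

Step 11. Oligomerisation may compete with ring closure, and control of the alkene geometry may be poor. The fallback sets out from 27 and comes back at 32; it closes the ring through a C8–C9 single bond and sets the alkene geometry afterwards. Acetal hydrolysis of 27 (1 M HCl, THF) should give the chloro aldehyde F7. Roskamp homologation (ethyl diazoacetate, cat. SnCl2, CH2Cl2) should give the β-keto ester F8. Intramolecular C-alkylation at high dilution (NaI, Cs2CO3, MeCN, 60 °C) should give the macrocyclic β-keto ester F9. Chelation-controlled enolisation and triflation (NaH, Tf2O, THF, −78 °C) should give the Z-enol triflate F10. Palladium-catalysed formate reduction with retention (Pd(OAc)2, PPh3, Bu3N, HCO2H, DMF, 60 °C) returns to 32.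

Further compounds
F1 | step 8 | 2-[(3Z,6R,9E)-12-chloro-6-(1-ethoxyethenyl)-3,9-dimethyldodeca-3,9-dien-1-yl]-1,3-dioxolane | C=C(OCC)[C@@H](C/C=C(/C)CCC1OCCO1)CC/C(C)=C/CCCl
F2 | step 8 | (3R,5Z)-3-[(3E)-6-chloro-3-methylhex-3-en-1-yl]-8-(1,3-dioxolan-2-yl)-6-methyloct-5-en-2-one | CC(=O)[C@@H](C/C=C(/C)CCC1OCCO1)CC/C(C)=C/CCCl
F3 | step 8 | (7R,9Z)-7-[(3E)-6-chloro-3-methylhex-3-en-1-yl]-12-(1,3-dioxolan-2-yl)-2,10-dimethyldodeca-2,9-dien-6-one | CC(C)=CCCC(=O)[C@@H](C/C=C(/C)CCC1OCCO1)CC/C(C)=C/CCCl
F4 | step 7 | 4,4,5,5-tetramethyl-2-(6-methylhepta-1,5-dien-2-yl)-1,3,2-dioxaborolane | C=C(CCC=C(C)C)B1OC(C)(C)C(C)(C)O1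
F5 | step 7 | 2-[(3S,6E)-9-chloro-6-methyl-2-(4-methylpent-3-en-1-yl)nona-1,6-dien-3-yl]-4,4,5,5-tetramethyl-1,3,2-dioxaborolane | C=C(CCC=C(C)C)[C@H](CC/C(C)=C/CCCl)B1OC(C)(C)C(C)(C)O1
F6 | step 7 | 2-[(2S,5E)-8-chloro-5-methyl-2-(6-methylhepta-1,5-dien-2-yl)oct-5-en-1-yl]-4,4,5,5-tetramethyl-1,3,2-dioxaborolane | C=C(CCC=C(C)C)[C@H](CC/C(C)=C/CCCl)CB1OC(C)(C)C(C)(C)O1
F7 | step 11 | (4Z,7R,10E)-13-chloro-4,10-dimethyl-7-(6-methylhepta-1,5-dien-2-yl)trideca-4,10-dienal | C=C(CCC=C(C)C)[C@@H](C/C=C(/C)CCC=O)CC/C(C)=C/CCCl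
F8 | step 11 | ethyl (6Z,9R,12E)-15-chloro-6,12-dimethyl-9-(6-methylhepta-1,5-dien-2-yl)-3-oxopentadeca-6,12-dienoate | C=C(CCC=C(C)C)[C@@H](C/C=C(/C)CCC(=O)CC(=O)OCC)CC/C(C)=C/CCCl
F9 | step 11 | ethyl (5Z,8R,11E)-5,11-dimethyl-8-(6-methylhepta-1,5-dien-2-yl)-2-oxocyclotetradeca-5,11-diene-1-carboxylate (both C1 epimers) | C=C(CCC=C(C)C)[C@H]1C/C=C(/C)CCC(=O)C(C(=O)OCC)CC/C=C(\C)CC1
F10 | step 11 | ethyl (1Z,5Z,8R,11E)-5,11-dimethyl-8-(6-methylhepta-1,5-dien-2-yl)-2-(trifluoromethylsulfonyloxy)cyclotetradeca-1,5,11-triene-1-carboxylate | C=C(CCC=C(C)C)[C@H]1C/C=C(/C)CC/C(OS(=O)(=O)C(F)(F)F)=C(/C(=O)OCC)CC/C=C(\C)CC1
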